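**Retrosynthetic overview**

1. The route rests on C2 of pyran ring B (O1, C2, C3, C4, C4a, C8a). C2 is a fully substituted ether carbon whose first two chain carbons, C1' and C2', can be carried as a vinyl group, so O1–C2 is cut back to a phenol and an E-trisubstituted allylic carbonate (enantioselective palladium allylic etherification).
2. C3=C4 is added directly after ring closure by DDQ dehydrogenation of the chroman, while the only other alkene is a vinyl group without allylic hydrogens.
3. Side chain: C2'–C3' by hydroboration of the vinyl group and B-alkyl Suzuki coupling with (E)-3-iodo-2-methylprop-2-en-1-ol; C5'–C6' by copper-mediated allylation of (S)-3,7-dimethyloct-6-en-1-yn-3-ol (C8' from Sharpless epoxidation of geraniol); C6'=C7' by hydride trans-reduction.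
4. The carbonate comes from 2-methylhydroquinone by monosilylation, ortho-formylation, Wittig reaction, hydrogenation, Horner–Wadsworth–Emmons olefination, reduction and carbonate formation.
5. Ring order: aromatic ring A is present from the start; ring B is the only ring formed (step 8).

Key step: step 8

Assumption: the ligand enantiomer is taken to be the one that converts the E-carbonate into the 2R chroman; the sense of induction is verified on the first run.

**Route**

Step 1
Reactants: 1 2-methylhydroquinone
Product: 2 2-methyl-4-(triisopropylsilyloxy)phenol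
Conditions: TIPSCl (1.0 equiv), imidazole, DMF, 0 °C to rt
Reagents that add atoms: triisopropylsilyl chloride, CC(C)[Si](Cl)(C(C)C)C(C)C
Why: Silylation of a phenol with a bulky chlorosilane and imidazole should favour the hydroxyl at C4, which has no ortho substituent, over the hydroxyl next to the methyl group; one equivalent of chlorosilane limits bis-silylation.

Step 2
Reactants: 2 2-methyl-4-(triisopropylsilyloxy)phenol
Product: 3 2-hydroxy-3-methyl-5-(triisopropylsilyloxy)benzaldehyde
Conditions: MgCl2, Et3N, (CH2O)n, MeCN, reflux
Reagents that add atoms: paraformaldehyde (as formaldehyde), C=O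
Why: Magnesium-phenoxide-directed ortho-formylation (Casnati–Skattebøl reaction) delivers formaldehyde only to the carbon ortho to the free hydroxyl, of which one is open, and a second formaldehyde oxidises the hydroxymethyl stage to the aldehyde.

Step 3
Reactants: 3 2-hydroxy-3-methyl-5-(triisopropylsilyloxy)benzaldehyde; 4 1-(triphenylphosphoranylidene)propan-2-one
Product: 5 (E)-4-[2-hydroxy-3-methyl-5-(triisopropylsilyloxy)phenyl]but-3-en-2-one
Conditions: toluene, 90 °C
Reagents that add atoms: none
Why: Wittig olefination with a ketone-stabilised ylide tolerates the free phenol and the aryl silyl ether (no hydroxide base is present) and should give the E-enone.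

Step 4
Reactants: 5 (E)-4-[2-hydroxy-3-methyl-5-(triisopropylsilyloxy)phenyl]but-3-en-2-one
Product: 6 4-[2-hydroxy-3-methyl-5-(triisopropylsilyloxy)phenyl]butan-2-one
Conditions: H2 (1 atm), Pd/C, EtOAc, rt
Reagents that add atoms: none
Why: Heterogeneous hydrogenation saturates the conjugated C=C bond much faster than the ketone or the arene; the product may sit partly as its cyclic hemiketal, which reacts as the ketone in step 5.

Step 5
Reactants: 6 4-[2-hydroxy-3-methyl-5-(triisopropylsilyloxy)phenyl]butan-2-one; 7 triethyl phosphonoacetate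
Product: 8 ethyl (E)-5-[2-hydroxy-3-methyl-5-(triisopropylsilyloxy)phenyl]-3-methylpent-2-enoate
Conditions: NaH (3.2 equiv), 7 (2 equiv), THF, 0 to 50 °C; chromatographic removal of the Z isomer
Reagents that add atoms: none
Why: Horner–Wadsworth–Emmons olefination of the methyl ketone (phenol carried as its sodium salt) should favour the E-enoate with the ester trans to the larger arylethyl group, the minor Z isomer being separated on silica; oxa-Michael closure is not expected because the phenoxide is a far weaker base than the ester enolate it would form.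

Step 6
Reactants: 8 ethyl (E)-5-[2-hydroxy-3-methyl-5-(triisopropylsilyloxy)phenyl]-3-methylpent-2-enoate
Product: 9 (E)-5-[2-hydroxy-3-methyl-5-(triisopropylsilyloxy)phenyl]-3-methylpent-2-en-1-ol
Conditions: iBu2AlH (3.5 equiv), CH2Cl2, −78 °C; aq. potassium sodium tartrate
Reagents that add atoms: none
Why: 1,2-Reduction of the conjugated ester by iBu2AlH at low temperature gives the allylic alcohol without touching the trisubstituted alkene or the silyl ether; geometric purity is checked by NOE at this stage.

Step 7
Reactants: 9 (E)-5-[2-hydroxy-3-methyl-5-(triisopropylsilyloxy)phenyl]-3-methylpent-2-en-1-ol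
Product: 10 (E)-5-[2-hydroxy-3-methyl-5-(triisopropylsilyloxy)phenyl]-3-methylpent-2-enyl methyl carbonate
Conditions: ClCO2Me (1.1 equiv), pyridine, CH2Cl2, −20 °C
Reagents that add atoms: methyl chloroformate, COC(=O)Cl
Why: Acylation with a chloroformate and pyridine at low temperature should be selective for the primary allylic alcohol over the hindered, di-ortho-substituted phenol, giving the mono-carbonate.

Step 8
Reactants: 10 (E)-5-[2-hydroxy-3-methyl-5-(triisopropylsilyloxy)phenyl]-3-methylpent-2-enyl methyl carbonate
Product: 11 (R)-2,8-dimethyl-6-(triisopropylsilyloxy)-2-vinylchroman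
Conditions: Pd2(dba)3·CHCl3 (2 mol %), trans-N,N'-(cyclohexane-1,2-diyl)bis[2-(diphenylphosphino)benzamide] (6 mol %, whichever enantiomer leads to the 2R chroman), AcOH (1 equiv), CH2Cl2, rt
Reagents that add atoms: none
Why: Zerovalent palladium ionises the allylic methyl carbonate with inversion to a cationic π-allyl complex held in the chiral pocket of the diphosphine, CO2 and methanol are released, and the phenol oxygen attacks the allyl face anti to palladium at the methyl-bearing terminus to form O1–C2. The closest known reaction type is the palladium-catalysed asymmetric allylic etherification (Tsuji–Trost reaction) of phenols tethered to trisubstituted allylic carbonates, which closes 2-methyl-2-vinylchromans. Ring B closes in a six-membered exo mode with the vinyl group (C1'–C2') left outside the ring, since attack at the unsubstituted terminus would need an eight-membered ring. The new stereocenter C2 is controlled by the ligand: the two diastereomeric π-allyl complexes should interconvert by π–σ–π exchange through the primary terminus faster than they cyclise, acetic acid slowing the cyclisation, so the product ratio follows the difference in cyclisation barriers inside the ligand pocket. The step needs enantioselectivity and attack at the substituted terminus; the first is secured by the geometrically pure E-allyl unit of 10 (the Z isomer would lead to the antipode) paired with one ligand enantiomer, the second by ring size and by the blocked ortho and para positions of the phenol, which rule out C-allylation.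

Step 9
Reactants: 11 (R)-2,8-dimethyl-6-(triisopropylsilyloxy)-2-vinylchroman
Product: 12 (S)-2,8-dimethyl-6-(triisopropylsilyloxy)-2-vinyl-2H-chromene
Conditions: DDQ (1.3 equiv), benzene, reflux, exclusion of light
Reagents that add atoms: none
Why: DDQ abstracts hydride from benzylic C4, the cation being stabilised by the ortho ether oxygen O1, and loss of a proton from C3 gives the 2H-chromene (oxidative dehydrogenation of a chroman); C2 is untouched, and its descriptor changes to S only because C3 now outranks the vinyl group.

Step 10
Reactants: 13 propargyl alcohol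
Product: 15 (E)-3-iodo-2-methylprop-2-en-1-ol, via alkenylalane 14 (not isolated)
Conditions: Me3Al (3 equiv), Cp2ZrCl2 (0.25 equiv), CH2Cl2, 0 °C to rt; then I2, THF, −30 to 0 °C
Reagents that add atoms: trimethylaluminium, C[Al](C)C; iodine, II
Why: Zirconium-catalysed syn-carboalumination of the terminal alkyne (Negishi carboalumination) places methyl on the internal carbon and aluminium on the terminal one, and iodinolysis with retention gives the E-iodide.

Step 11
Reactants: 12 (S)-2,8-dimethyl-6-(triisopropylsilyloxy)-2-vinyl-2H-chromene; 15 (E)-3-iodo-2-methylprop-2-en-1-ol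
Product: 17 (E)-5-[(2S)-2,8-dimethyl-6-(triisopropylsilyloxy)-2H-chromen-2-yl]-2-methylpent-2-en-1-ol, via B-alkyl-9-BBN borane 16 (not isolated)
Conditions: 9-BBN-H (1.3 equiv), THF, 0 °C to rt; then aq. K3PO4, 15, PdCl2(dppf) (5 mol %), AsPh3 (10 mol %), DMF, rt
Reagents that add atoms: 9-borabicyclo[3.3.1]nonane, B1C2CCCC1CCC2 (its boron bicycle is carried by 16 only)
Why: 9-BBN hydroborates the monosubstituted vinyl group at its terminal carbon in preference to the cyclic, aryl-conjugated C3=C4 bond, and the primary alkylborane couples with the alkenyl iodide under catalysis by zerovalent palladium (B-alkyl Suzuki–Miyaura coupling) with retention of the E geometry; C2 is not involved.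

Step 12
Reactants: 18 geraniol
Product: 19 (2S,3S)-2,3-epoxygeraniol
Conditions: Ti(OiPr)4 (5 mol %), L-(+)-diethyl tartrate (7 mol %), t-BuOOH, 4 Å molecular sieves, CH2Cl2, −20 °C
Reagents that add atoms: tert-butyl hydroperoxide, CC(C)(C)OO
Why: Sharpless asymmetric epoxidation is selective for the allylic C2=C3 double bond, and L-(+)-diethyl tartrate should direct oxygen to the face that gives the (2S,3S)-epoxide, which fixes the future carbinol carbon C8'.

Step 13
Reactants: 19 (2S,3S)-2,3-epoxygeraniol
Product: 20 (2R,3S)-1-chloro-2,3-epoxy-3,7-dimethyloct-6-ene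
Conditions: PPh3, CCl4, NaHCO3, reflux
Reagents that add atoms: tetrachloromethane, ClC(Cl)(Cl)Cl
Why: Appel chlorination converts the primary alcohol to the chloride under near-neutral conditions that leave the epoxide and both stereocenters untouched (the C2 descriptor changes by priority only).

Step 14
Reactants: 20 (2R,3S)-1-chloro-2,3-epoxy-3,7-dimethyloct-6-ene
Product: 21 (S)-3,7-dimethyloct-6-en-1-yn-3-ol
Conditions: n-BuLi (3.3 equiv), THF, −78 to −30 °C; aq. NH4Cl
Reagents that add atoms: none
Why: Base-induced double elimination of a 2,3-epoxy chloride: deprotonation at C1 opens the epoxide to a chlorovinyl alkoxide, loss of HCl gives the lithium acetylide, and since the C3–O bond is never broken the tertiary carbinol keeps its configuration.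

Step 15
Reactants: 17 (E)-5-[(2S)-2,8-dimethyl-6-(triisopropylsilyloxy)-2H-chromen-2-yl]-2-methylpent-2-en-1-ol
Product: 22 (2S)-2-[(E)-5-bromo-4-methylpent-3-en-1-yl]-2,8-dimethyl-6-(triisopropylsilyloxy)-2H-chromene
Conditions: CBr4, PPh3, CH2Cl2, −20 to 0 °C; used without storage
Reagents that add atoms: tetrabromomethane, BrC(Br)(Br)Br
Why: Appel bromination of the primary allylic alcohol gives the allylic bromide with the position and geometry of the double bond unchanged, and the aryl silyl ether and the chromene are inert to the neutral conditions.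

Step 16
Reactants: 22 (2S)-2-[(E)-5-bromo-4-methylpent-3-en-1-yl]-2,8-dimethyl-6-(triisopropylsilyloxy)-2H-chromene; 21 (S)-3,7-dimethyloct-6-en-1-yn-3-ol
Product: 23 (6S,10E)-13-[(2S)-2,8-dimethyl-6-(triisopropylsilyloxy)-2H-chromen-2-yl]-2,6,10-trimethyltrideca-2,10-dien-7-yn-6-ol
Conditions: CuI (20 mol %), K2CO3, n-Bu4NBr (10 mol %), DMF, rt, argon
Reagents that add atoms: none
Why: Copper-acetylide alkylation: the acetylide formed from the terminal alkyne with CuI and carbonate should displace the primary allylic bromide at its unhindered CH2 terminus (SN2 rather than SN2′, whose terminus is more substituted), forming C5'–C6' as a skipped enyne; the tertiary hydroxyl needs no protection and neither stereocenter is involved.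

Step 17
Reactants: 23 (6S,10E)-13-[(2S)-2,8-dimethyl-6-(triisopropylsilyloxy)-2H-chromen-2-yl]-2,6,10-trimethyltrideca-2,10-dien-7-yn-6-ol
Product: 24 (6S,7E,10E)-13-[(2S)-2,8-dimethyl-6-(triisopropylsilyloxy)-2H-chromen-2-yl]-2,6,10-trimethyltrideca-2,7,10-trien-6-ol
Conditions: NaAlH2(OCH2CH2OCH3)2 (3 equiv), THF, 0 °C to rt; aq. potassium sodium tartrate
Reagents that add atoms: none
Why: Hydroxyl-directed trans-hydroalumination of the propargylic alcohol: the aluminium alkoxide delivers hydride to the proximal alkyne carbon and aluminium to the distal one in an anti sense, and protonolysis on work-up gives the E-alkene; isolated and aryl-conjugated alkenes are not reduced.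

Step 18
Reactants: 24 (6S,7E,10E)-13-[(2S)-2,8-dimethyl-6-(triisopropylsilyloxy)-2H-chromen-2-yl]-2,6,10-trimethyltrideca-2,7,10-trien-6-ol
Product: 25 (2S)-2-[(3E,6E,8S)-8-hydroxy-4,8,12-trimethyltrideca-3,6,11-trien-1-yl]-2,8-dimethyl-2H-chromen-6-ol
Conditions: n-Bu4NF (1.2 equiv), AcOH (1.2 equiv), THF, 0 °C, exclusion of light and air
Reagents that add atoms: none
Why: Fluoride cleaves the aryl silyl ether through Si–F bond formation under buffered, non-acidic conditions that spare the tertiary allylic alcohol, the skipped diene and the chromene.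

**Compound list**

1 | 2-methylhydroquinone | Cc1cc(O)ccc1O | starting material
2 | 2-methyl-4-(triisopropylsilyloxy)phenol | Cc1cc(O[Si](C(C)C)(C(C)C)C(C)C)ccc1O | intermediate
3 | 2-hydroxy-3-methyl-5-(triisopropylsilyloxy)benzaldehyde | Cc1cc(O[Si](C(C)C)(C(C)C)C(C)C)cc(C=O)c1O | intermediate
4 | 1-(triphenylphosphoranylidene)propan-2-one | CC(=O)C=P(c1ccccc1)(c1ccccc1)c1ccccc1 | starting material
5 | (E)-4-[2-hydroxy-3-methyl-5-(triisopropylsilyloxy)phenyl]but-3-en-2-one | CC(=O)/C=C/c1cc(O[Si](C(C)C)(C(C)C)C(C)C)cc(C)c1O | intermediate
6 | 4-[2-hydroxy-3-methyl-5-(triisopropylsilyloxy)phenyl]butan-2-one | CC(=O)CCc1cc(O[Si](C(C)C)(C(C)C)C(C)C)cc(C)c1O | intermediate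
7 | triethyl phosphonoacetate | CCOC(=O)CP(=O)(OCC)OCC | starting material
8 | ethyl (E)-5-[2-hydroxy-3-methyl-5-(triisopropylsilyloxy)phenyl]-3-methylpent-2-enoate | CCOC(=O)/C=C(\C)CCc1cc(O[Si](C(C)C)(C(C)C)C(C)C)cc(C)c1O | intermediate
9 | (E)-5-[2-hydroxy-3-methyl-5-(triisopropylsilyloxy)phenyl]-3-methylpent-2-en-1-ol | OC/C=C(\C)CCc1cc(O[Si](C(C)C)(C(C)C)C(C)C)cc(C)c1O | intermediate
10 | (E)-5-[2-hydroxy-3-methyl-5-(triisopropylsilyloxy)phenyl]-3-methylpent-2-enyl methyl carbonate | COC(=O)OC/C=C(\C)CCc1cc(O[Si](C(C)C)(C(C)C)C(C)C)cc(C)c1O | intermediate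
11 | (R)-2,8-dimethyl-6-(triisopropylsilyloxy)-2-vinylchroman | C=C[C@@]1(C)CCc2cc(O[Si](C(C)C)(C(C)C)C(C)C)cc(C)c2O1 | intermediate
12 | (S)-2,8-dimethyl-6-(triisopropylsilyloxy)-2-vinyl-2H-chromene | C=C[C@@]1(C)C=Cc2cc(O[Si](C(C)C)(C(C)C)C(C)C)cc(C)c2O1 | intermediate
13 | propargyl alcohol | C#CCO | starting material
14 | (E)-alkenylalane Me2Al–CH=C(CH3)–CH2OAlMe2 (not isolated) | C[Al](C)/C=C(\C)CO[Al](C)C | intermediate
15 | (E)-3-iodo-2-methylprop-2-en-1-ol | OC/C(C)=C/I | intermediate
16 | 9-{2-[(2S)-2,8-dimethyl-6-(triisopropylsilyloxy)-2H-chromen-2-yl]ethyl}-9-borabicyclo[3.3.1]nonane (not isolated) | C1CCC2CCCC1B2CC[C@@]1(C)C=Cc2cc(O[Si](C(C)C)(C(C)C)C(C)C)cc(C)c2O1 | intermediate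
17 | (E)-5-[(2S)-2,8-dimethyl-6-(triisopropylsilyloxy)-2H-chromen-2-yl]-2-methylpent-2-en-1-ol | OC/C(C)=C/CC[C@@]1(C)C=Cc2cc(O[Si](C(C)C)(C(C)C)C(C)C)cc(C)c2O1 | intermediate
18 | geraniol | CC(C)=CCC/C(C)=C/CO | starting material
19 | (2S,3S)-2,3-epoxygeraniol | OC[C@@H]1O[C@@]1(C)CCC=C(C)C | intermediate
20 | (2R,3S)-1-chloro-2,3-epoxy-3,7-dimethyloct-6-ene | ClC[C@@H]1O[C@@]1(C)CCC=C(C)C | intermediate
21 | (S)-3,7-dimethyloct-6-en-1-yn-3-ol | CC(C)=CCC[C@](C)(O)C#C | intermediate
22 | (2S)-2-[(E)-5-bromo-4-methylpent-3-en-1-yl]-2,8-dimethyl-6-(triisopropylsilyloxy)-2H-chromene | BrC/C(C)=C/CC[C@@]1(C)C=Cc2cc(O[Si](C(C)C)(C(C)C)C(C)C)cc(C)c2O1 | intermediate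
23 | (6S,10E)-13-[(2S)-2,8-dimethyl-6-(triisopropylsilyloxy)-2H-chromen-2-yl]-2,6,10-trimethyltrideca-2,10-dien-7-yn-6-ol | CC(C)=CCC[C@](C)(O)C#CC/C(C)=C/CC[C@@]1(C)C=Cc2cc(O[Si](C(C)C)(C(C)C)C(C)C)cc(C)c2O1 | intermediate
24 | (6S,7E,10E)-13-[(2S)-2,8-dimethyl-6-(triisopropylsilyloxy)-2H-chromen-2-yl]-2,6,10-trimethyltrideca-2,7,10-trien-6-ol | CC(C)=CCC[C@](C)(O)/C=C/C/C(C)=C/CC[C@@]1(C)C=Cc2cc(O[Si](C(C)C)(C(C)C)C(C)C)cc(C)c2O1 | intermediate
25 | (2S)-2-[(3E,6E,8S)-8-hydroxy-4,8,12-trimethyltrideca-3,6,11-trien-1-yl]-2,8-dimethyl-2H-chromen-6-ol | CC(C)=CCC[C@](C)(O)/C=C/C/C(C)=C/CC[C@@]1(C)C=Cc2cc(O)cc(C)c2O1 | target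

**Step count**

Total: 18 steps. Longest linear sequence: 14 steps (steps 1 to 9, 11, 15, 16, 17, 18); steps 10 and 12 to 14 are side branches.

**Steps most likely to fail**

Step 8 (key step). The enantioselectivity may be too low if the first-formed π-allyl diastereomer cyclises before it equilibrates, or if traces of the Z-carbonate leak through to the antipode. The fallback changes the stereo-determining event to a reagent-controlled epoxidation followed by invertive ring closure. It sets out from allylic alcohol 9: Sharpless epoxidation (Ti(OiPr)4, L-(+)-diethyl tartrate, t-BuOOH, CH2Cl2, −20 °C) should give the epoxy alcohol F1 with 2S,3S configuration. Camphorsulfonic acid in CH2Cl2 then lets the phenol oxygen open the epoxide at its fully substituted carbon in a six-membered exo closure with inversion, giving the chroman diol F2 with the 2R configuration. Deoxygenation of the terminal 1,2-diol with PPh3, I2 and imidazole in toluene (Garegg–Samuelsson olefination) comes back to the route at vinylchroman 11.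

Step 9. Hydride abstraction may occur at the 8-methyl group, or the silyloxyarene may be oxidised by electron transfer instead of reaction at C4; conversion may stall; and optical purity may erode if the chromene ring-opens reversibly under light or prolonged heating. The fallback replaces hydride transfer by radical chemistry and sets out from 11: Wohl–Ziegler bromination (N-bromosuccinimide, AIBN, PhCF3, 80 °C) at the secondary benzylic C4 gives the 4-bromochroman F3 as a mixture of C4 epimers, and dehydrobromination with DBU in THF at rt comes back to the route at chromene 12.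

Step 16. The acetylide may attack in the SN2′ sense, the bromide may undergo allylic transposition with loss of the E geometry, the alkyne may homocouple oxidatively, and the base may remove the aryl silyl group. The fallback makes the C6'=C7' alkene before the coupling and joins the fragments under neutral conditions. It sets out from alkynol 21: palladium-catalysed hydrostannation (Bu3SnH, PdCl2(PPh3)2, THF, 0 °C) gives the E-alkenylstannane F4. Stille coupling of this stannane with allylic bromide 22 (Pd2(dba)3, AsPh3, THF, 50 °C) forms C5'–C6' at the unsubstituted allyl terminus and comes back to the route at 24, so step 17 is bypassed.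

**Further compounds**

F1 | step 8 | [(2S,3S)-3-{2-[2-hydroxy-3-methyl-5-(triisopropylsilyloxy)phenyl]ethyl}-3-methyloxiran-2-yl]methanol | OC[C@@H]1O[C@@]1(C)CCc1cc(O[Si](C(C)C)(C(C)C)C(C)C)cc(C)c1O
F2 | step 8 | (1S)-1-[(2R)-2,8-dimethyl-6-(triisopropylsilyloxy)chroman-2-yl]ethane-1,2-diol | OC[C@H](O)[C@@]1(C)CCc2cc(O[Si](C(C)C)(C(C)C)C(C)C)cc(C)c2O1
F3 | step 9 | (2R)-4-bromo-2,8-dimethyl-6-(triisopropylsilyloxy)-2-vinylchroman (both C4 epimers) | C=C[C@@]1(C)CC(Br)c2cc(O[Si](C(C)C)(C(C)C)C(C)C)cc(C)c2O1
F4 | step 16 | (S,E)-3,7-dimethyl-1-(tributylstannyl)octa-1,6-dien-3-ol | CC(C)=CCC[C@](C)(O)/C=C/[Sn](CCCC)(CCCC)CCCC
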